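The autumn and spring runs differ in their partner charge and were both followed to 40.0 min, so their readings can be laid side by side.

all flasks: substrate 0.86 M
- autumn: partner 0.60 equiv; run made earlier
- spring: partner 0.90 equiv; run made earlier
- flask: partner 1.20 equiv; time 1.0 h

- autumn (time / min: substrate / %, first product / %): 3.00: 98.9, 0.9; 10.0: 95.9, 2.9; 15.0: 95.9, 2.6; 25.0: 93.6, 4.9; 40.0: 91.8, 6.1
- spring (time / min: substrate / %, first product / %): 8.00: 94.8, 4.0; 15.0: 93.2, 4.9; 20.0: 92.8, 5.4; 30.0: 90.2, 7.1; 40.0: 87.9, 8.6

(scatter of a reading: 0.5 percentage points)

1. the substrate standing at 1.0 h, as a percentage of the substrate charged
2. the first product standing at 1.0 h, as a percentage of the substrate charged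
3. the bis adduct standing at 1.0 h, as a percentage of the substrate charged

- a reading or a percentage of first product counts all its forms, free or not
- a reading of substrate is of its free form alone

Work with the fraction of substrate left, not the fraction made: take minus its natural logarithm and divide by the equivalents of partner. At 40.0 min this gives 0.143 for autumn and 0.143 for spring, so in these two runs the partner charge enters as a plain factor.

Two of us carry this figure to the flask differently. The first holds a steady view, the pseudo-first-order picture, in which the figure grows in proportion to time. Stretched to 1.0 h, it becomes 0.214, and with 1.20 equiv of partner the flask keeps 77.3% of its substrate.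

The second points to the earlier readings. At 15.0 min the runs stand at 0.0698 and 0.0782, already about half of the later figure, though only 0.375 of the time has passed. So a quick start is followed by a slower climb, the figure gaining 0.0689 on average over the 25.0 min between those readings.

I side with the second. Continuing that climb at the same pace gives the loss per equivalent at the asked time, 0.198, so the flask keeps 78.8%.

The forecast, on the same side because “Rates fall far faster than the partner is used up”, gives 80% substrate, 14% first product and 6% bis adduct, its substrate standing above my figure.

The flask gives 79.5% substrate, 14.0% first product and 0.771% bis adduct, nearer the second view than the first.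

    partner + first product → bis adduct (k = 0.0142 L mol⁻¹ min⁻¹)
    substrate + first product ⇌ idle adduct, settled at all times (K = 1.00 L mol⁻¹)
    substrate + partner → first product (k = 0.0130 L mol⁻¹ min⁻¹)
    partner ⇌ dormant form (K = 4.30, k = 0.303 min⁻¹)

In this flask free partner is down to 26.0% of its charge at 0.100 h and stands at 16.1% at 1.00 h, while partner and dormant form relax with a half-life of 1.86 min. Reckoned back from the result, the loss per equivalent is 0.191, against my 0.198. For the neighbour charged with 0.300 equiv, the carried figure gives 94.2%, the steady figure gives 93.8%, and that neighbour holds 94.2% of its substrate.

(The numbers in the tables were generated by integration on assumed constants.)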